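At the reading, 1.0 min after the start, you want a quick number for [product] in the flasks below, and your hunch is that a bigger charge of solid substrate buys more product by then. I would test that hunch before touching any intermediate.

in all of them: gas 10 mM (held); time 1.0 min

| charge | solid substrate |
|---|---|
| cedar | 0.050 M |
| oak | 0.10 M |
| ash | 0.20 M |

    starting material → intermediate A (k1 = 0.066 s⁻¹)
    intermediate A → intermediate B (k2 = 0.0056 s⁻¹)
    coupling partner + intermediate B ⇌ intermediate C (K3 = 100 L mol⁻¹, k3 = 1.1 L mol⁻¹ s⁻¹)
    coupling partner + intermediate A ⇌ product (K4 = 220 L mol⁻¹, k4 = 0.89 L mol⁻¹ s⁻¹)
    solid substrate ⇌ starting material, rate k5*(cs5 - [starting material]) while solid is left; crystals form when [starting material] > cs5 (cs5 = 29 mM, k5 = 0.0087 s⁻¹)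
    gas ⇌ coupling partner, rate k6*(csat - [coupling partner]) (k6 = 0.048 s⁻¹, csat = 10 mM)

- given per volume of solution although it is solid: solid substrate
- at the start none of coupling partner is dissolved
- at the start none of the solid substrate is in solution
- "hardly changes" means that all values lie within two and a half points (for a concentration: within two and a half percent of the largest)
- run time (cedar): 1.0 min

- [product] at the end for cedar, oak, ash, in this order
- how the row runs (falls all the way / rises, then falls / hardly changes / falls, then rises / rises all the way)

Look first at what the charge can do. The dissolving rate is its coefficient times the gap between the solubility and [starting material], and the amount of solid does not appear in it, so the feed is zero-order in the solid for as long as some remains. Since [starting material] begins at nothing and can only narrow that gap, the feed is at its largest at the start, and the coefficient 0.0087 s⁻¹ times the solubility 29 mM gives what I call the ceiling feed, 15.1 mM min⁻¹.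

Over the run that allows at most 15.1 mM to dissolve, which comes to 30.3% of cedar's solid, and the ceiling is smaller than the smallest charge. So solid stands in each flask at the reading, each flask gets the same feed from the same law, and I expect a flat row, against your hunch. That is as far as I go by hand, and I commit to no height.

The forecast agrees on the shape and adds a height, 0.0014 M, 0.0014 M and 0.0014 M, so that the row hardly changes, on the ground that “the solid never runs out”.

The simulation gives 0.00142 M, 0.00142 M and 0.00142 M, so the row hardly changes. Cedar holds 72.5% of its solid substrate at the reading, so 13.8 mM has dissolved, less than the ceiling of 15.1 mM. Run the ceiling feed on to 10.0 min for ash: at most 75.7% of its charge can have dissolved, which leaves at least 24.3%, and the ash flask then holds 32.9%.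

The numbers were drawn at random within sensible limits; no experiment stands behind them.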